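The ratio I carry is one molecule's odds in the ochre flask: how fast mono adduct is gained against how fast it is lost.

| flask | substrate | gas | remark | time |
|---|---|---|---|---|
| ochre | 0.063 M | 28 mM (held) | the very flask that is asked about, followed so far |  |
| flask | 0.063 M | 28 mM (held) |  | 40 h |

- ochre (time / h: mono adduct / %): 0.250: 8; 0.417: 16; 0.667: 30; 0.833: 32; 1.33: 42; 2.00: 35; 3.00: 20

(readings scatter by 2 percentage points)

- at the start none of the gas is in solution

- when, up to 40 h, the flask holds most mono adduct
- the amount of mono adduct, in percent of the substrate charged, at that time

1. Between 0.417 h and 0.667 h, the ochre readings gain, as a share of the charge, 0.560 h⁻¹.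

2. Between 2.00 h and 3.00 h, they fall with an apparent first-order constant of 0.560 h⁻¹.

3. The gain divided by the fall is 1.00, and this I call my fork ratio. It is a rough reading with the scatter of the points behind it, not a constant of the ochre flask; at the start none of the gas is in solution.

4. Now I turn the question round. For a top later than these readings, the ochre flask would have to make more mono adduct than it loses at 3.00 h. Instead the readings drop by 15 percentage points, against a scatter of 2 points for one reading.

5. A two-step series with a ratio near one tops out at about one part in e of the charge. So, with a small correction for the distance of 1.00 from one, I commit to 36.8% near 1.33 h, below the single highest reading of 42%.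

The forecast gives 1.3 h and 41%, a higher top than mine, and says: “This is the same flask, so nothing later exceeds it”.

    partner + mono adduct → bis adduct (k = 0.00903 M⁻¹ s⁻¹)
    partner + other mono adduct → bis adduct (k = 0.0113 M⁻¹ s⁻¹)
    partner → decomposed reagent (k = 2.42 × 10⁻⁴ s⁻¹)
    substrate + partner → mono adduct (k = 0.0181 M⁻¹ s⁻¹)
    substrate + partner → other mono adduct (k = 0.00951 M⁻¹ s⁻¹)
    gas ⇌ partner, rate k6*(csat - [partner]) (kL = 0.00120 s⁻¹)

The flask reaches 38.1% at 1.39 h, when other mono adduct stands at 18.5%. My top from the fork ratio lies 1.3 points below that. The neighbour flask has 0.038 M of substrate; the fork ratio of 1.00, put in unchanged, gives 36.8% for it, and that flask holds 38.1% at its top.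

The earlier runs and the new flask stem from a simulated flask with constants of no real substance; scatter was added.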